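**Plan**

1. Retrosynthesis (side chain on C-8 numbered C-1 to C-9 outward from ring A): after global desilylation, the aryl–C-3 bond is cut first as an anti-SN2' arylation of an allylic picolinate, which moves the alkene to C-3/C-4 and puts an oxygen on C-5. The C-7 carbinol then goes back to a ketone (Evans–Tishchenko), the C-5–C-6 bond is cut as an aldol, the enal C=C by cross-metathesis, the C-1–C-2 bond by allylboration and the C-8–CHO bond by formylation of the flavanone.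
2. Feature used: in the side chain of ring A the C-6 methylene lies between the alkene CH (C-5) and the carbinol carbon C-7 that carries the 4-hydroxyphenethyl group, and the alkene is flanked on its far side by the ArCH centre C-3. With one oxygen added at C-5 this is the β-hydroxy ketone formed when the methyl group of 4-(4-hydroxyphenyl)butan-2-one adds to an enal, and the E-CH(Ar)–CH=CH unit is the 1,3-transposed form of the resulting allylic ester.
3. Forward: rings A, B and C come intact from (2S)-naringenin; the chain grows outward from C-8 (CHO, allyl carbinol, enal), the butanone half is joined by the aldol, and the aryl group on C-3 enters last with allylic transposition.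
4. Stereochemistry: C-2 of the flavanone from naringenin; the (S)-benzylic carbinol from Ipc2B-allyl; the temporary C-5 carbinol from Ipc2BCl, relayed 1,3-anti to the (S)-carbinol C-7 and by anti-SN2' to the (R)-ArCH centre and the E-alkene.

Key step: step 9

Assumption: (2S)-naringenin of high enantiomeric purity is taken as the commercial chiral-pool starting material, and C-2 is kept away from alkoxide or hydroxide bases throughout.
Abbreviations: TBS = tert-butyldimethylsilyl; Ipc = isopinocampheyl.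

Step 1
Reactants: 1 (2S)-naringenin
Product: 2 (2S)-5-hydroxy-7-(TBSO)-2-[4-(TBSO)phenyl]chroman-4-one
Conditions: TBSCl (2.2 equiv), imidazole, DMF, 0 °C → rt
Reagents that add atoms: tert-butyldimethylsilyl chloride, CC(C)(C)[Si](C)(C)Cl
Why: Silyl ether formation: the 7- and 4'-phenols should silylate while the 5-OH, hydrogen-bonded to the C-4 carbonyl, stays free, and imidazole is too weak a base to open ring C.

Step 2
Reactants: 2 bis-silyl ether
Product: 3 (2S)-5-methoxy-7-(TBSO)-2-[4-(TBSO)phenyl]chroman-4-one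
Conditions: MeI (excess), Ag2O, 4 Å MS, CH2Cl2, rt, dark
Reagents that add atoms: iodomethane, CI
Why: Purdie methylation (Ag2O/MeI) should O-methylate the chelated 5-OH without an alkoxide base, so neither retro-oxa-Michael opening at C-2 nor loss of the aryl silyl ethers is expected.

Step 3
Reactants: 3 5-O-methyl flavanone
Product: 4 (2S)-8-iodo-5-methoxy-7-(TBSO)-2-[4-(TBSO)phenyl]chroman-4-one
Conditions: NIS (1.05 equiv), TFA (10 mol%), MeCN, 0 °C
Reagents that add atoms: N-iodosuccinimide, O=C1CCC(=O)N1I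
Why: Electrophilic aromatic iodination of ring A should go to C-8, which lies between O-1 and the 7-silyloxy group and para to the 5-methoxy group, because C-6 is flanked by the methoxy and silyloxy substituents and ring B carries only one oxygen.

Step 4
Reactants: 4 8-iodoflavanone
Product: 5 (2S)-5-methoxy-4-oxo-7-(TBSO)-2-[4-(TBSO)phenyl]chroman-8-carbaldehyde
Conditions: Pd(PPh3)4 (5 mol%), CO (3 atm), Bu3SnH (slow addition), toluene, 50 °C
Reagents that add atoms: carbon monoxide, [C-]#[O+]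
Why: Palladium-catalysed reductive carbonylation (formylation): oxidative addition of the aryl iodide to zerovalent palladium, CO insertion and hydride transfer from Bu3SnH should give the aldehyde under neutral conditions.

Step 5
Reactants: 5 flavanone-8-carbaldehyde
Product: 7 (2S)-8-[(1S)-1-hydroxybut-3-enyl]-5-methoxy-7-(TBSO)-2-[4-(TBSO)phenyl]chroman-4-one, via borinate ester 6 (not isolated)
Conditions: (−)-Ipc2B(allyl), Et2O, −78 °C; then MeOH, pH 7 buffer, 30% H2O2, 0 °C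
Reagents that add atoms: (−)-B-allyldiisopinocampheylborane [(+)-α-pinene series], C=CCB([C@@H]1C[C@@H]2C[C@H]([C@H]1C)C2(C)C)[C@@H]1C[C@@H]2C[C@H]([C@H]1C)C2(C)C
Why: Brown allylboration: the allylborane adds through a chair six-membered transition state to the si face of the aldehyde (reagent control by the Ipc groups), which should set the (S)-carbinol, while the C-4 ketone does not react at −78 °C and the buffered oxidative work-up avoids base.

Step 6
Reactants: 7 homoallylic alcohol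
Product: 8 (2S)-8-[(1S)-1-(TBSO)but-3-enyl]-5-methoxy-7-(TBSO)-2-[4-(TBSO)phenyl]chroman-4-one
Conditions: TBSOTf, 2,6-lutidine, CH2Cl2, −78 → 0 °C
Reagents that add atoms: tert-butyldimethylsilyl triflate, CC(C)(C)[Si](C)(C)OS(=O)(=O)C(F)(F)F
Why: Silyl ether formation with the silyl triflate should protect the hindered benzylic carbinol, which must not quench the boron enolate of step 9 or form an alkoxide in step 12.

Step 7
Reactants: 8 terminal alkene
Product: 9 (2E,5S)-5-(TBSO)-5-{(2S)-5-methoxy-4-oxo-7-(TBSO)-2-[4-(TBSO)phenyl]chroman-8-yl}pent-2-enal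
Conditions: (E)-crotonaldehyde (5 equiv), second-generation Hoveyda–Grubbs catalyst RuCl2(H2IMes)(=CH-C6H4-2-OiPr) (5 mol%), CH2Cl2, 40 °C
Reagents that add atoms: (E)-but-2-enal, C/C=C/C=O
Why: Olefin cross-metathesis of the terminal alkene with the electron-poor partner crotonaldehyde should give the E-enal under thermodynamic control with loss of propene.

Step 8
Reactants: 10 4-(4-hydroxyphenyl)butan-2-one
Product: 11 4-[4-(TBSO)phenyl]butan-2-one
Conditions: TBSCl, imidazole, DMF, rt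
Reagents that add atoms: tert-butyldimethylsilyl chloride, CC(C)(C)[Si](C)(C)Cl
Why: Silyl ether formation should mask the phenol, whose proton would otherwise quench the enol borinate in step 9.

Step 9
Reactants: 9 enal; 11 silylated butanone
Product: 14 (2S)-8-[(1S,3E,5R)-5-hydroxy-7-oxo-1-(TBSO)-9-[4-(TBSO)phenyl]non-3-enyl]-5-methoxy-7-(TBSO)-2-[4-(TBSO)phenyl]chroman-4-one, via enol borinate 12 (not isolated), via boron aldolate 13 (not isolated)
Conditions: 11, (−)-Ipc2BCl, Et3N, Et2O, 0 °C; then 9, −78 → −20 °C; MeOH, pH 7 buffer, 30% H2O2, 0 °C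
Reagents that add atoms: none
Why: Paterson boron aldol (the Ipc2BCl-mediated aldol of a methyl ketone with an enal is the closest known reaction type): the bulky chloroborane with Et3N enolises 11 on its methyl group to enol borinate 12, which adds 1,2 to the aldehyde of 9 through a cyclic six-membered transition state to give aldolate 13 and, after buffered oxidative work-up, the β-hydroxy ketone 14. This joins the two fragments through the bond between the aldehyde carbon (the later alkene CH, C-5) and the ketone methyl carbon (the later chain CH2, C-6). No ring is closed. The new carbinol centre is reagent-controlled: the Ipc groups of the (+)-α-pinene series direct a methyl-ketone enolate to the re face of the aldehyde, which should make the (5R)-carbinol the major isomer, while the existing centres of 9 lie four or more atoms away and should not bias the addition. This carbinol is a temporary centre: it relays its configuration to C-7 (step 10) and to the ArCH centre and the E-alkene (step 12), and its oxygen then leaves the molecule. The step needs the aldehyde to react in preference to the C-4 ketone and 1,2- in preference to 1,4-addition, which the boron enolate at −78 °C secures, and methyl-side enolisation, which the bulky borane with Et3N secures.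

Step 10
Reactants: 14 β-hydroxy ketone
Product: 15 (2S)-8-[(1S,3E,5R,7S)-7-hydroxy-5-(pyridine-2-carbonyloxy)-1-(TBSO)-9-[4-(TBSO)phenyl]non-3-enyl]-5-methoxy-7-(TBSO)-2-[4-(TBSO)phenyl]chroman-4-one
Conditions: pyridine-2-carbaldehyde (4 equiv), SmI2 (30 mol%), THF, −10 °C
Reagents that add atoms: pyridine-2-carbaldehyde, O=Cc1ccccn1
Why: Evans–Tishchenko reduction: the hemiacetal formed by the aldehyde on the C-5 hydroxyl delivers hydride intramolecularly to the C-7 ketone within a chelate of trivalent samarium, which should set the 1,3-anti (7S)-carbinol and leave the allylic oxygen as its picolinate, the leaving group for step 12; the C-4 ketone has no β-hydroxyl and should not be reduced.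

Step 11
Reactants: 15 hydroxy picolinate
Product: 16 (2S)-8-[(1S,3E,5R,7S)-5-(pyridine-2-carbonyloxy)-1,7-bis(TBSO)-9-[4-(TBSO)phenyl]non-3-enyl]-5-methoxy-7-(TBSO)-2-[4-(TBSO)phenyl]chroman-4-one
Conditions: TBSOTf, 2,6-lutidine, CH2Cl2, −78 °C
Reagents that add atoms: tert-butyldimethylsilyl triflate, CC(C)(C)[Si](C)(C)OS(=O)(=O)C(F)(F)F
Why: Silyl ether formation on the free C-7 carbinol should prevent magnesium alkoxide formation and 1,3-migration of the picolinate in the next step.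

Step 12
Reactants: 16 allylic picolinate; 17 (4-bromophenoxy)(tert-butyl)dimethylsilane
Product: 19 (2S)-8-[(1S,3R,4E,7S)-1,7-bis(TBSO)-3,9-bis[4-(TBSO)phenyl]non-4-enyl]-5-methoxy-7-(TBSO)-2-[4-(TBSO)phenyl]chroman-4-one, via arylmagnesium bromide 18 (not isolated)
Conditions: 17, Mg, THF, rt; CuBr·SMe2 (0.5 equiv per ArMgBr), −40 °C; then 16, −40 → −20 °C
Reagents that add atoms: none
Why: Copper-mediated anti-SN2' arylation of a secondary allylic picolinate: magnesium chelation by the picolinate nitrogen and carbonyl activates the leaving group, and the arylcopper reagent attacks C-3 anti to the C–O bond in the allylic-strain-minimised conformer, which should set the (R)-ArCH centre, give the E-alkene and remove the temporary oxygen, while organocopper reagents of this kind spare ketones at low temperature.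

Step 13
Reactants: 19 hexasilyl ether
Product: 20 (2S)-7-hydroxy-8-[(1S,3R,4E,7S)-1,7-dihydroxy-3,9-bis(4-hydroxyphenyl)non-4-enyl]-2-(4-hydroxyphenyl)-5-methoxychroman-4-one
Conditions: HF·pyridine, pyridine, THF, 0 °C → rt
Reagents that add atoms: none
Why: Global desilylation with pyridine-buffered HF should cleave all six silyl ethers without base, so C-2 does not epimerise, and without free strong acid, so the ortho-hydroxybenzylic alcohol does not ionise.

**Compound list**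

1 | (2S)-naringenin, (2S)-5,7-dihydroxy-2-(4-hydroxyphenyl)chroman-4-one | Oc1cc(O)cc2c1C(=O)C[C@@H](c1ccc(O)cc1)O2 | starting material
2 | (2S)-5-hydroxy-7-(TBSO)-2-[4-(TBSO)phenyl]chroman-4-one | Oc1cc(O[Si](C)(C)C(C)(C)C)cc2c1C(=O)C[C@@H](c1ccc(O[Si](C)(C)C(C)(C)C)cc1)O2 | intermediate
3 | (2S)-5-methoxy-7-(TBSO)-2-[4-(TBSO)phenyl]chroman-4-one | COc1cc(O[Si](C)(C)C(C)(C)C)cc2c1C(=O)C[C@@H](c1ccc(O[Si](C)(C)C(C)(C)C)cc1)O2 | intermediate
4 | (2S)-8-iodo-5-methoxy-7-(TBSO)-2-[4-(TBSO)phenyl]chroman-4-one | COc1cc(O[Si](C)(C)C(C)(C)C)c(I)c2c1C(=O)C[C@@H](c1ccc(O[Si](C)(C)C(C)(C)C)cc1)O2 | intermediate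
5 | (2S)-5-methoxy-4-oxo-7-(TBSO)-2-[4-(TBSO)phenyl]chroman-8-carbaldehyde | COc1cc(O[Si](C)(C)C(C)(C)C)c(C=O)c2c1C(=O)C[C@@H](c1ccc(O[Si](C)(C)C(C)(C)C)cc1)O2 | intermediate
6 | diisopinocampheylborinate ester of 7 (O-boryl homoallylic alkoxide) | COc1cc(O[Si](C)(C)C(C)(C)C)c([C@@H](OB([C@@H]2C[C@@H]3C[C@H]([C@H]2C)C3(C)C)[C@@H]2C[C@@H]3C[C@H]([C@H]2C)C3(C)C)CC=C)c2c1C(=O)C[C@@H](c1ccc(O[Si](C)(C)C(C)(C)C)cc1)O2 | intermediate
7 | (2S)-8-[(1S)-1-hydroxybut-3-enyl]-5-methoxy-7-(TBSO)-2-[4-(TBSO)phenyl]chroman-4-one | COc1cc(O[Si](C)(C)C(C)(C)C)c([C@@H](O)CC=C)c2c1C(=O)C[C@@H](c1ccc(O[Si](C)(C)C(C)(C)C)cc1)O2 | intermediate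
8 | (2S)-8-[(1S)-1-(TBSO)but-3-enyl]-5-methoxy-7-(TBSO)-2-[4-(TBSO)phenyl]chroman-4-one | COc1cc(O[Si](C)(C)C(C)(C)C)c([C@@H](O[Si](C)(C)C(C)(C)C)CC=C)c2c1C(=O)C[C@@H](c1ccc(O[Si](C)(C)C(C)(C)C)cc1)O2 | intermediate
9 | (2E,5S)-5-(TBSO)-5-{(2S)-5-methoxy-4-oxo-7-(TBSO)-2-[4-(TBSO)phenyl]chroman-8-yl}pent-2-enal | COc1cc(O[Si](C)(C)C(C)(C)C)c([C@@H](O[Si](C)(C)C(C)(C)C)C/C=C/C=O)c2c1C(=O)C[C@@H](c1ccc(O[Si](C)(C)C(C)(C)C)cc1)O2 | intermediate
10 | 4-(4-hydroxyphenyl)butan-2-one (raspberry ketone) | CC(=O)CCc1ccc(O)cc1 | starting material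
11 | 4-[4-(TBSO)phenyl]butan-2-one | CC(=O)CCc1ccc(O[Si](C)(C)C(C)(C)C)cc1 | intermediate
12 | 4-[4-(TBSO)phenyl]but-1-en-2-yl diisopinocampheylborinate (enol borinate of 11) | C=C(CCc1ccc(O[Si](C)(C)C(C)(C)C)cc1)OB([C@@H]1C[C@@H]2C[C@H]([C@H]1C)C2(C)C)[C@@H]1C[C@@H]2C[C@H]([C@H]1C)C2(C)C | intermediate
13 | O-diisopinocampheylboryl aldolate of 14 | COc1cc(O[Si](C)(C)C(C)(C)C)c([C@@H](O[Si](C)(C)C(C)(C)C)C/C=C/[C@H](OB([C@@H]2C[C@@H]3C[C@H]([C@H]2C)C3(C)C)[C@@H]2C[C@@H]3C[C@H]([C@H]2C)C3(C)C)CC(=O)CCc2ccc(O[Si](C)(C)C(C)(C)C)cc2)c2c1C(=O)C[C@@H](c1ccc(O[Si](C)(C)C(C)(C)C)cc1)O2 | intermediate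
14 | (2S)-8-[(1S,3E,5R)-5-hydroxy-7-oxo-1-(TBSO)-9-[4-(TBSO)phenyl]non-3-enyl]-5-methoxy-7-(TBSO)-2-[4-(TBSO)phenyl]chroman-4-one | COc1cc(O[Si](C)(C)C(C)(C)C)c([C@@H](O[Si](C)(C)C(C)(C)C)C/C=C/[C@H](O)CC(=O)CCc2ccc(O[Si](C)(C)C(C)(C)C)cc2)c2c1C(=O)C[C@@H](c1ccc(O[Si](C)(C)C(C)(C)C)cc1)O2 | intermediate
15 | (2S)-8-[(1S,3E,5R,7S)-7-hydroxy-5-(pyridine-2-carbonyloxy)-1-(TBSO)-9-[4-(TBSO)phenyl]non-3-enyl]-5-methoxy-7-(TBSO)-2-[4-(TBSO)phenyl]chroman-4-one | COc1cc(O[Si](C)(C)C(C)(C)C)c([C@@H](O[Si](C)(C)C(C)(C)C)C/C=C/[C@H](OC(=O)c2ccccn2)C[C@@H](O)CCc2ccc(O[Si](C)(C)C(C)(C)C)cc2)c2c1C(=O)C[C@@H](c1ccc(O[Si](C)(C)C(C)(C)C)cc1)O2 | intermediate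
16 | (2S)-8-[(1S,3E,5R,7S)-5-(pyridine-2-carbonyloxy)-1,7-bis(TBSO)-9-[4-(TBSO)phenyl]non-3-enyl]-5-methoxy-7-(TBSO)-2-[4-(TBSO)phenyl]chroman-4-one | COc1cc(O[Si](C)(C)C(C)(C)C)c([C@@H](O[Si](C)(C)C(C)(C)C)C/C=C/[C@H](OC(=O)c2ccccn2)C[C@@H](O[Si](C)(C)C(C)(C)C)CCc2ccc(O[Si](C)(C)C(C)(C)C)cc2)c2c1C(=O)C[C@@H](c1ccc(O[Si](C)(C)C(C)(C)C)cc1)O2 | intermediate
17 | (4-bromophenoxy)(tert-butyl)dimethylsilane | CC(C)(C)[Si](C)(C)Oc1ccc(Br)cc1 | starting material
18 | [4-(TBSO)phenyl]magnesium bromide | CC(C)(C)[Si](C)(C)Oc1ccc([Mg]Br)cc1 | intermediate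
19 | (2S)-8-[(1S,3R,4E,7S)-1,7-bis(TBSO)-3,9-bis[4-(TBSO)phenyl]non-4-enyl]-5-methoxy-7-(TBSO)-2-[4-(TBSO)phenyl]chroman-4-one | COc1cc(O[Si](C)(C)C(C)(C)C)c([C@@H](O[Si](C)(C)C(C)(C)C)C[C@H](/C=C/C[C@@H](O[Si](C)(C)C(C)(C)C)CCc2ccc(O[Si](C)(C)C(C)(C)C)cc2)c2ccc(O[Si](C)(C)C(C)(C)C)cc2)c2c1C(=O)C[C@@H](c1ccc(O[Si](C)(C)C(C)(C)C)cc1)O2 | intermediate
20 | (2S)-7-hydroxy-8-[(1S,3R,4E,7S)-1,7-dihydroxy-3,9-bis(4-hydroxyphenyl)non-4-enyl]-2-(4-hydroxyphenyl)-5-methoxychroman-4-one (CNP0415883.1) | COc1cc(O)c([C@@H](O)C[C@H](/C=C/C[C@@H](O)CCc2ccc(O)cc2)c2ccc(O)cc2)c2c1C(=O)C[C@@H](c1ccc(O)cc1)O2 | target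

**Count and risks**

Total step count: 13. Longest linear sequence: 12 steps (1 → 20 through steps 1–7 and 9–13).

Steps most likely to fail:

Step 12. What may go wrong: the arylcopper reagent may add to or enolise the C-4 carbonyl of ring C, or transfer its aryl group to the picolinate carbonyl or to C-5 without transposition. The fallback replaces the organocopper substitution by a base-free palladium-catalysed syn-SN2' arylation with an arylboronic acid; it sets out from 9 and 11 and comes back at 19. The aldol of step 9 is run with (+)-Ipc2BCl of the (−)-α-pinene series, which should give the C-5 epimer, the (5S)-β-hydroxy ketone F1. Narasaka–Prasad reduction (Et2BOMe, NaBH4, THF/MeOH, −78 °C) should give the 1,3-syn diol F2, and acetylation (Ac2O, pyridine, DMAP) the diacetate F3. Palladium-catalysed γ-selective allyl–aryl coupling of the allylic acetate with [4-(TBSO)phenyl]boronic acid (Pd(OAc)2, 1,10-phenanthroline, AgSbF6, ClCH2CH2Cl, 60 °C) delivers the aryl group syn to the acetate and tolerates ketones; it should give the arylated acetate F4 with the same (3R,4E) arrangement as 19. Neutral tin-catalysed methanolysis ([t-Bu2Sn(OH)Cl]2, MeOH/THF) should free the C-7 alcohol F5, and TBSOTf/2,6-lutidine returns to 19.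

Step 10. What may go wrong: the pyridine nitrogen of the aldehyde or of the product ester may sequester the samarium catalyst so that hydride transfer stalls, or the ester may migrate to the new hydroxyl. The fallback separates reduction and ester formation; it sets out from 14 and comes back at 19. Evans–Saksena reduction (Me4NBH(OAc)3, AcOH/MeCN, −30 °C) should give the 1,3-anti diol F6, and Steglich esterification of both hydroxyls with picolinic acid (EDC·HCl, DMAP, CH2Cl2) the bis-picolinate F7. The arylcopper reagent of step 12 should substitute only the allylic picolinate and give the arylated ester F8, which keeps the picolinate on the C-7 oxygen. Chelation-assisted methanolysis (Cu(OAc)2·H2O, MeOH/CH2Cl2) should then give the alcohol F5 already described in the fallback to step 12, and TBSOTf/2,6-lutidine returns to 19.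

Step 9. What may go wrong: poor facial selectivity of the reagent-controlled boron aldol, which would carry the wrong C-5 configuration into both later stereocentres. The fallback replaces the stoichiometric chiral boron enolate by a catalytic enantioselective Mukaiyama aldol addition; it sets out from 11 and comes back at 14. Ketone 11 is converted (LDA, TMSCl, THF, −78 °C) into its trimethylsilyl enol ether F9. Addition of F9 to enal 9 under SiCl4 activated by a chiral bisphosphoramide Lewis base (i-Pr2NEt, CH2Cl2, −78 °C; catalyst antipode chosen for re-face attack) should give 14 after aqueous work-up.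

**Further compounds**

F1 | step 12 | (2S)-8-[(1S,3E,5S)-5-hydroxy-7-oxo-1-(TBSO)-9-[4-(TBSO)phenyl]non-3-enyl]-5-methoxy-7-(TBSO)-2-[4-(TBSO)phenyl]chroman-4-one | COc1cc(O[Si](C)(C)C(C)(C)C)c([C@@H](O[Si](C)(C)C(C)(C)C)C/C=C/[C@@H](O)CC(=O)CCc2ccc(O[Si](C)(C)C(C)(C)C)cc2)c2c1C(=O)C[C@@H](c1ccc(O[Si](C)(C)C(C)(C)C)cc1)O2
F2 | step 12 | (2S)-8-[(1S,3E,5S,7S)-5,7-dihydroxy-1-(TBSO)-9-[4-(TBSO)phenyl]non-3-enyl]-5-methoxy-7-(TBSO)-2-[4-(TBSO)phenyl]chroman-4-one | COc1cc(O[Si](C)(C)C(C)(C)C)c([C@@H](O[Si](C)(C)C(C)(C)C)C/C=C/[C@@H](O)C[C@@H](O)CCc2ccc(O[Si](C)(C)C(C)(C)C)cc2)c2c1C(=O)C[C@@H](c1ccc(O[Si](C)(C)C(C)(C)C)cc1)O2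
F3 | step 12 | (2S)-8-[(1S,3E,5S,7S)-5,7-diacetoxy-1-(TBSO)-9-[4-(TBSO)phenyl]non-3-enyl]-5-methoxy-7-(TBSO)-2-[4-(TBSO)phenyl]chroman-4-one | COc1cc(O[Si](C)(C)C(C)(C)C)c([C@@H](O[Si](C)(C)C(C)(C)C)C/C=C/[C@@H](OC(C)=O)C[C@@H](OC(C)=O)CCc2ccc(O[Si](C)(C)C(C)(C)C)cc2)c2c1C(=O)C[C@@H](c1ccc(O[Si](C)(C)C(C)(C)C)cc1)O2
F4 | step 12 | (2S)-8-[(1S,3R,4E,7S)-7-acetoxy-1-(TBSO)-3,9-bis[4-(TBSO)phenyl]non-4-enyl]-5-methoxy-7-(TBSO)-2-[4-(TBSO)phenyl]chroman-4-one | COc1cc(O[Si](C)(C)C(C)(C)C)c([C@@H](O[Si](C)(C)C(C)(C)C)C[C@H](/C=C/C[C@@H](OC(C)=O)CCc2ccc(O[Si](C)(C)C(C)(C)C)cc2)c2ccc(O[Si](C)(C)C(C)(C)C)cc2)c2c1C(=O)C[C@@H](c1ccc(O[Si](C)(C)C(C)(C)C)cc1)O2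
F5 | step 12 | (2S)-8-[(1S,3R,4E,7S)-7-hydroxy-1-(TBSO)-3,9-bis[4-(TBSO)phenyl]non-4-enyl]-5-methoxy-7-(TBSO)-2-[4-(TBSO)phenyl]chroman-4-one | COc1cc(O[Si](C)(C)C(C)(C)C)c([C@@H](O[Si](C)(C)C(C)(C)C)C[C@H](/C=C/C[C@@H](O)CCc2ccc(O[Si](C)(C)C(C)(C)C)cc2)c2ccc(O[Si](C)(C)C(C)(C)C)cc2)c2c1C(=O)C[C@@H](c1ccc(O[Si](C)(C)C(C)(C)C)cc1)O2
F6 | step 10 | (2S)-8-[(1S,3E,5R,7S)-5,7-dihydroxy-1-(TBSO)-9-[4-(TBSO)phenyl]non-3-enyl]-5-methoxy-7-(TBSO)-2-[4-(TBSO)phenyl]chroman-4-one | COc1cc(O[Si](C)(C)C(C)(C)C)c([C@@H](O[Si](C)(C)C(C)(C)C)C/C=C/[C@H](O)C[C@@H](O)CCc2ccc(O[Si](C)(C)C(C)(C)C)cc2)c2c1C(=O)C[C@@H](c1ccc(O[Si](C)(C)C(C)(C)C)cc1)O2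
F7 | step 10 | (2S)-8-[(1S,3E,5R,7S)-5,7-bis(pyridine-2-carbonyloxy)-1-(TBSO)-9-[4-(TBSO)phenyl]non-3-enyl]-5-methoxy-7-(TBSO)-2-[4-(TBSO)phenyl]chroman-4-one | COc1cc(O[Si](C)(C)C(C)(C)C)c([C@@H](O[Si](C)(C)C(C)(C)C)C/C=C/[C@H](OC(=O)c2ccccn2)C[C@@H](OC(=O)c2ccccn2)CCc2ccc(O[Si](C)(C)C(C)(C)C)cc2)c2c1C(=O)C[C@@H](c1ccc(O[Si](C)(C)C(C)(C)C)cc1)O2
F8 | step 10 | (2S)-8-[(1S,3R,4E,7S)-7-(pyridine-2-carbonyloxy)-1-(TBSO)-3,9-bis[4-(TBSO)phenyl]non-4-enyl]-5-methoxy-7-(TBSO)-2-[4-(TBSO)phenyl]chroman-4-one | COc1cc(O[Si](C)(C)C(C)(C)C)c([C@@H](O[Si](C)(C)C(C)(C)C)C[C@H](/C=C/C[C@@H](OC(=O)c2ccccn2)CCc2ccc(O[Si](C)(C)C(C)(C)C)cc2)c2ccc(O[Si](C)(C)C(C)(C)C)cc2)c2c1C(=O)C[C@@H](c1ccc(O[Si](C)(C)C(C)(C)C)cc1)O2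
F9 | step 9 | {4-[4-(TBSO)phenyl]but-1-en-2-yloxy}trimethylsilane | C=C(CCc1ccc(O[Si](C)(C)C(C)(C)C)cc1)O[Si](C)(C)C
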